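Decide first whether this flask is to be counted by its charges or by its clocks, for my colleague and I hold opposite views of it.

    2 Ym → Wa (k1 = 1.3 × 10⁶ /M/s)
    Dz + Kj → Wu + Zo (k2 = 1.0 × 10⁶ /M/s)
    Dz + Ym → Ty + Zo (k3 = 22000 /M/s)
    Dx → Uj (k4 = 0.034 /h)
    2 Qi → Xo (k5 = 3.8 × 10⁸ /M/s)
    Qa + Zo → Rx + Qi (k6 = 29000 /M/s)
    Dx + Zo → Gu + Ym (k7 = 1.3 × 10⁵ /M/s)
    Aj ⇌ Dz, rate k8*(cs8 - [Dz]) while solid is left; crystals form when [Dz] > cs8 (cs8 = 3.6 mM, k8 = 0.13 /h)
    Ez → 2 Kj (k9 = 0.010 /h)

Aj 10 mM; Dx 20.0 mM; Qa 3.00 mM; Ez 0.18 mM; time 15 d

1. the state of affairs at 15 d: stopped, and by what, or still going (for what has run out or reacted, a solid counts together with what of it has only dissolved) (Dx has run out first / it is still moving / all of Aj has reacted)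
2. how much Gu there is at 15 d, in percent of the Aj charged

- for a step with 2 of a species take k times the square, and two of it per event
- solid, in amounts per volume of the solution: Aj
- at the start none of Aj is in solution
- what has only dissolved of Aj counts as not reacted
- the reaction counts as stopped when no species that holds the Aj changes by six tenths of a point or more over the second half of the time
- run time (flask): 15 d

We agree on the chain: Ez gives two Kj, Kj on Dz gives Zo, and Zo either meets Dx, which makes Gu and Ym, and Ym on Dz returns Zo, or it meets Qa and the chain ends, so the chain length, Gu per radical, is the rate of Zo on Dx over that of Zo on Qa, 29.9 at the starting charges. My colleague counts charges: Dx stands at 2.00 equivalents, which makes Aj the limiting reagent, and Ez holds radicals worth 3.60% of the Aj charge, which at that chain length comes to 108%, enough on paper to take the whole of Aj into Gu.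

I count clocks, because Dx has a half-life of 0.85 d on its way to Uj against 2.9 d for Ez, so Dx leaves the flask faster than Ez releases its radicals. Weighting the release by the Dx still there keeps the share 0.227 of them, and I call what remains the radical dose, the fraction of the Aj charge in radicals that find Dx alive: 0.818%. Dose times chain length gives Gu at 24.5%, and the state at the asked time is Dx has run out first.

The forecast takes my side with Dx has run out first and Gu at 22.5%, a little below my figure, holding that Qa “dominates termination by intercepting Zo”.

The flask gives Dx has run out first, with Dx at 0% and Gu at 22.4%, and the neighbour with 0.75 mM of Qa moves towards my colleague's count, with Gu at 68.5%, though Dz still holds 28.1% of the Aj charge there and Dx stands at 0%. In this flask at 0.760 d, Dx had a half-life of 6.3 d by the step to Gu against 0.85 d by the step to Uj. At the asked time Uj stands at 88.8% of the Dx charge, and Gu over the dose reads a chain length of 27.4. With 12 mM of Dx the dose stays 0.818%, the shorter chain gives 14.7%, and that neighbour stands at 13.5%.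

The numbers are those of an exercise; what happens was integrated by code.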